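All runs are calculated on assumed constants; scatter was added.

If second end groups are used up in the south-east flask, its late readings tell how they were shared between the two steps that draw on them.

common to all: second end groups 0.0196 M

|  | first end groups | third end groups | remark | time |
|---|---|---|---|---|
| south-east | 0.020 M | 10 mM | the very flask that is asked about, followed so far |  |
| south | 0.013 M | 10 mM | run made earlier |  |
| flask | 0.020 M | 10.0 mM |  | 8.0 d |

| south-east: time / d | south-east: links / % | south: time / d | south: links / % |
|---|---|---|---|
| 1.25 | 65.4 | 0.417 | 54.1 |
| 2.50 | 68.2 | 0.833 | 69.1 |
| 4.00 | 69.4 | 1.25 | 76.8 |
| 5.00 | 71.0 | 1.67 | 79.7 |
| 6.00 | 69.5 | 2.00 | 83.6 |
| 8.00 | 71.1 | 2.50 | 85.6 |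

(scatter of a reading: 1 percentage point)

* links, in percent of the first end groups first charged, at 8.0 d
* the remedy with the largest gain of links, or "none" below 2 percentage points (summer / midnight / dawn / dusk / none)
* links present, with what was taken out counted in, in percent of the first end groups first charged, after summer
* links present, with what was taken out counted in, in percent of the first end groups first charged, after midnight

- summer: change nothing and wait 4.0 d more
- midnight: at 8.0 d take out 90% of the links then present, then wait 4.0 d
- dawn: at 8.0 d add first end groups, 50.0% of the amount charged, then wait 4.0 d
- dusk: at 8.0 d add second end groups, 50.0% of the amount charged, then wait 4.0 d

- what is taken out of links is counted as made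
- what was read earlier has a scatter of 1 percentage point, one standard deviation
- what may be going on: 2 third end groups -> homo dimer; first end groups + second end groups -> links; second end groups + third end groups -> links of the second sort
- additions bring no volume worth counting

The two columns differ in shape. South-east readings from 4.00 d on scatter about 70.2%, with 29.8% of the first end groups free. The south run, charged with less first end groups, is still climbing at 85.6%, so no fixed conversion holds the south-east flask. Second end groups are then the likely limiting reagent there, and the part that links did not take, 28.3% of their charge, would sit in links of the second sort.

Both steps use second end groups. If each goes with the product of its two partners, the free shares of first and third end groups keep one relation. South-east gives 1.50 for the split number, a selectivity factor: the logarithm of the free share of first end groups over the logarithm of the free share of third end groups. Third end groups lost to homo dimer are left out of that free share, so the number is a working figure for this charge.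

The reckoning here commits to 70.2% at 8.0 d. Summer, midnight and dawn then offer no new links, unless links revert. Dusk brings second end groups worth 49.0% of the first end groups charged, more than their free share.

The forecast reads 70.7%, 0.50 percentage points above this reckoning, with 70.9% after summer, 71% after midnight and dusk as best: “Adding second end groups converts the leftover first end groups”.

The flask gives 70.1%, 70.1% after summer, 70.1% after midnight, and dusk gains 28 points.

    2 third end groups → homo dimer (k = 2.06 M⁻¹ h⁻¹)
    first end groups + second end groups → links (k = 6.63 M⁻¹ h⁻¹)
    second end groups + third end groups → links of the second sort (k = 6.12 M⁻¹ h⁻¹)

Links in this flask have come to rest: second end groups stand at 0%, and at ten times the time links read 70.1%. That wait still moves third end groups from 8.46% to 1.20% of their charge and homo dimer from 0.00179 M to 0.00215 M. Held at the split number, 70.1% of links goes with 28.3% of second end groups in links of the second sort; the flask holds 28.4%, a match that repeats the balance the number was made from and so tests nothing. The verdict on waiting would have been wrong at a look at 0.800 d: links stood at 60.0% then and 70.0% at 4.00 d.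

A neighbour of the flask, charged alike except for third end groups, holds 0.017 M of them. With the split number kept and its second end groups shared out as above, trials from one half, halving the miss, give 58.3% and then 59.3% of links; the computed flask gives 60.2%.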